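**Retrosynthetic overview**

1. The three phenols are freed last from MOM ethers. Before that, the pyran ring is closed onto a finished ring A by forming C4–C4a and O1–C8a together, from a ring-A aryl iodide (iodine on the future C8a) and the (R)-bromohydrin HOCH2–CH(ring B)–CH2Br.
2. Enabling feature: C8a and C4a are adjacent ring-A carbons, an ipso/ortho pair towards one halogen. C4a is the only unhindered C–H next to C8a, because C8 is flanked by the 7-oxygen. The O1–C2–C3–C4 chain is a 1,3-difunctional unit, the opened form of a prochiral 3-aryloxetane, and its stereocentre C3 lies β to both bonds formed.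
3. The bromohydrin comes from catalyst-controlled, strain-releasing desymmetrising opening of the 3-(ring B)oxetane, itself made by Negishi coupling of the ring-B bromide with oxetan-3-ylzinc iodide.
4. Rings A and B are the same 4-(1,1-dimethylallyl)resorcinol unit, so one aryl bromide serves both. It is made from 5-bromo-2-fluorophenol by SNAr with isobutyronitrile anion, reduction and methylenation. Copper-catalysed Br→I exchange gives the ring-A partner; Br→OH, then bromination, gives the ring-B partner.
5. Ring order: both benzene rings are bought; the oxetane is carried in and opened; the pyran ring is the only ring built, in the key step.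

Key step: step 11

Remark: the sense of induction of the squaramide catalyst in step 10 cannot be taken from analogy for this ortho-substituted aryl group; the catalyst antipode that delivers the (R)-bromohydrin is to be identified on the first run and then used throughout.

**Route**

Step 1
Reactants: 1 5-bromo-2-fluorophenol
Product: 2 MOM ether 4-bromo-1-fluoro-2-(methoxymethoxy)benzene
Conditions: MOMCl, i-Pr2NEt, CH2Cl2, 0 °C → rt
Reagents that add atoms: chloromethyl methyl ether, COCCl
Why: O-alkylation of the phenol with an α-chloro ether (MOM protection) gives an acetal that should withstand the strong bases, organometallics and palladium steps ahead.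

Step 2
Reactants: 2 MOM ether 4-bromo-1-fluoro-2-(methoxymethoxy)benzene
Product: 3 nitrile 2-[4-bromo-2-(methoxymethoxy)phenyl]-2-methylpropanenitrile
Conditions: i-PrCN, KHMDS, toluene, 60 °C
Reagents that add atoms: isobutyronitrile, CC(C)C#N
Why: Nucleophilic aromatic substitution of an aryl fluoride by the potassium anion of a secondary nitrile; the ortho acetal oxygen and para bromine lower the barrier, and fluoride is displaced in preference to bromide because addition is rate-limiting in the addition–elimination pathway.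

Step 3
Reactants: 3 nitrile 2-[4-bromo-2-(methoxymethoxy)phenyl]-2-methylpropanenitrile
Product: 4 aldehyde 2-[4-bromo-2-(methoxymethoxy)phenyl]-2-methylpropanal
Conditions: DIBAL-H, toluene, −78 → −40 °C; then aq. AcOH/NaOAc, 0 °C → rt
Reagents that add atoms: water, O
Why: Partial DIBAL-H reduction of a nitrile followed by buffered hydrolysis should give the aldehyde; the quaternary α-carbon rules out enolisation and over-reduction is slow at low temperature.

Step 4
Reactants: 4 aldehyde 2-[4-bromo-2-(methoxymethoxy)phenyl]-2-methylpropanal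
Product: 5 aryl bromide 4-bromo-2-(methoxymethoxy)-1-(2-methylbut-3-en-2-yl)benzene
Conditions: Ph3PCH3Br, KOt-Bu, THF, 0 °C → rt
Reagents that add atoms: methyltriphenylphosphonium bromide, C[P+](c1ccccc1)(c1ccccc1)c1ccccc1.[Br-]
Why: Wittig methylenation of a non-enolisable neopentyl-type aldehyde completes the 1,1-dimethylallyl group.

Step 5
Reactants: 5 aryl bromide 4-bromo-2-(methoxymethoxy)-1-(2-methylbut-3-en-2-yl)benzene
Product: 6 aryl iodide 4-iodo-2-(methoxymethoxy)-1-(2-methylbut-3-en-2-yl)benzene
Conditions: NaI, CuI (5 mol %), trans-N,N'-dimethylcyclohexane-1,2-diamine (10 mol %), 1,4-dioxane, 110 °C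
Reagents that add atoms: sodium iodide, [Na+].[I-]
Why: Copper-catalysed halogen exchange (aromatic Finkelstein reaction) at the unhindered C–Br bond, driven towards the aryl iodide by the poor solubility of NaBr in dioxane; the acetal and the alkene are inert to these neutral conditions.

Step 6
Reactants: 5 aryl bromide 4-bromo-2-(methoxymethoxy)-1-(2-methylbut-3-en-2-yl)benzene
Product: 9 phenol 3-(methoxymethoxy)-4-(2-methylbut-3-en-2-yl)phenol, via aryllithium 7 (not isolated), via dimethyl boronate 8 (not isolated)
Conditions: n-BuLi, THF, −78 °C; B(OMe)3, −78 °C → rt; then H2O2, aq. NaOH, 0 °C → rt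
Reagents that add atoms: n-butyllithium, [Li]CCCC (lithium of 7 only); trimethyl borate, COB(OC)OC (boron and methoxy groups of 8 only); hydrogen peroxide, OO (oxygen of the phenol 9)
Why: Bromine–lithium exchange, which at −78 °C is faster than deprotonation next to the acetal, then borylation of the aryllithium and oxidative 1,2-aryl migration (boronate oxidation) turn C–Br into C–OH; an isolated monosubstituted alkene is inert to alkaline peroxide.

Step 7
Reactants: 9 phenol 3-(methoxymethoxy)-4-(2-methylbut-3-en-2-yl)phenol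
Product: 10 bis-MOM arene 2,4-bis(methoxymethoxy)-1-(2-methylbut-3-en-2-yl)benzene
Conditions: MOMCl, i-Pr2NEt, CH2Cl2, 0 °C → rt
Reagents that add atoms: chloromethyl methyl ether, COCCl
Why: MOM protection of the new phenol gives both ring-B oxygens the same base-stable acetal.

Step 8
Reactants: 10 bis-MOM arene 2,4-bis(methoxymethoxy)-1-(2-methylbut-3-en-2-yl)benzene
Product: 11 ring-B bromide 1-bromo-2,4-bis(methoxymethoxy)-5-(2-methylbut-3-en-2-yl)benzene
Conditions: NBS, MeCN, 0 °C, dark
Reagents that add atoms: N-bromosuccinimide, O=C1CCC(=O)N1Br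
Why: Electrophilic aromatic bromination should go to the only unhindered C–H that is para to one acetal oxygen and ortho to the other (the C–H between the two oxygens is shielded), and the activated ring should react faster than the hindered monosubstituted alkene.

Step 9
Reactants: 11 ring-B bromide 1-bromo-2,4-bis(methoxymethoxy)-5-(2-methylbut-3-en-2-yl)benzene; 12 3-iodooxetane
Product: 14 oxetane 3-[2,4-bis(methoxymethoxy)-5-(2-methylbut-3-en-2-yl)phenyl]oxetane, via oxetan-3-ylzinc iodide 13 (not isolated)
Conditions: 12, Zn dust, LiCl, THF, 40 °C; then 11, Pd(OAc)2 (2 mol %), 2-dicyclohexylphosphino-2',6'-bis(dimethylamino)biphenyl (4 mol %), THF/toluene, rt → 40 °C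
Reagents that add atoms: zinc, [Zn] (zinc of 13 only)
Why: Negishi coupling of a secondary alkylzinc halide with an ortho-substituted aryl bromide under a biaryl dialkylphosphine ligand, whose fast reductive elimination outruns β-hydride elimination; in the four-membered ring, chain-walking cannot move the attachment point.

Step 10
Reactants: 14 oxetane 3-[2,4-bis(methoxymethoxy)-5-(2-methylbut-3-en-2-yl)phenyl]oxetane
Product: 16 bromohydrin (2R)-2-[2,4-bis(methoxymethoxy)-5-(2-methylbut-3-en-2-yl)phenyl]-3-bromopropan-1-ol, via trimethylsilyl ether 15 (not isolated)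
Conditions: TMSBr, chiral squaramide hydrogen-bond donor (from 3,5-bis(trifluoromethyl)aniline, squaric acid and a tert-leucine 2-arylpyrrolidine amide, 5 mol %), t-BuOMe, −78 °C; then MeOH, citric acid (cat.), 0 °C
Reagents that add atoms: bromotrimethylsilane, C[Si](C)(C)Br
Why: Enantioselective desymmetrising ring opening of a prochiral 3-aryloxetane with TMSBr under chiral squaramide catalysis: the catalyst-bound bromide attacks one of the two enantiotopic CH2–O carbons of the silylated oxetane in an SN2 step driven by ring strain, so the C3 stereocentre is set by the catalyst (antipode chosen for R), and mild methanolysis frees the primary alcohol.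

Step 11
Reactants: 6 aryl iodide 4-iodo-2-(methoxymethoxy)-1-(2-methylbut-3-en-2-yl)benzene; 16 bromohydrin (2R)-2-[2,4-bis(methoxymethoxy)-5-(2-methylbut-3-en-2-yl)phenyl]-3-bromopropan-1-ol
Product: 17 tri-MOM isoflavan (3R)-3-[2,4-bis(methoxymethoxy)-5-(2-methylbut-3-en-2-yl)phenyl]-7-(methoxymethoxy)-6-(2-methylbut-3-en-2-yl)-3,4-dihydro-2H-chromene
Conditions: Pd(OAc)2 (10 mol %), 2-dicyclohexylphosphino-2',6'-diisopropoxybiphenyl (20 mol %), 1-butylbicyclo[2.2.1]hept-2-ene (bridgehead-substituted norbornene, 50 mol %), Cs2CO3, 1,4-dioxane, 100 °C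
Reagents that add atoms: none
Why: Proposed new method: zerovalent palladium inserts into the C–I bond of 6, the norbornene inserts and a five-membered aryl–norbornyl palladacycle forms by C–H palladation at the future C4a; this divalent palladacycle takes up the primary C–Br bond of 16 by SN2-type oxidative addition to tetravalent palladium and reductively eliminates the C4–C4a bond, norbornene is expelled by β-carbon elimination, and the resulting arylpalladium alkoxide forms the O1–C8a bond by C–O reductive elimination at the ipso carbon. The closest known reaction types are the palladium/norbornene ortho-alkylation/ipso-etherification annulation of aryl iodides with epoxides to 2,3-dihydrobenzofurans and the ortho-alkylation/ipso-amination annulation with bromoalkylamines to tetrahydroquinolines; new here are the six-membered C–O closure from a 1,3-bromohydrin and an aryl iodide that lacks an ortho substituent. The one ring formed, the pyran ring, closes by reductive elimination from a seven-membered aryl(alkoxo)palladium chelate, a 6-exo-type attack of the tethered oxygen on the ipso carbon. No new stereocentre is formed: C3 comes from 16, lies β to both reacting atoms and is not touched, so the (R) configuration should be retained. The step needs site selectivity (C4a over C8), single rather than double ortho-alkylation, and ring closure rather than Heck reaction at the vinyl groups: the 7-acetal shields C8, the bridgehead substituent on the norbornene forces its extrusion after one ortho functionalisation, and intramolecular alkoxide capture together with the neopentyl-type hindrance of the 1,1-dimethylallyl alkenes disfavours Heck pathways.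

Step 12
Reactants: 17 tri-MOM isoflavan (3R)-3-[2,4-bis(methoxymethoxy)-5-(2-methylbut-3-en-2-yl)phenyl]-7-(methoxymethoxy)-6-(2-methylbut-3-en-2-yl)-3,4-dihydro-2H-chromene
Product: 18 manuifolin E (3R)-3-[2,4-dihydroxy-5-(2-methylbut-3-en-2-yl)phenyl]-6-(2-methylbut-3-en-2-yl)-3,4-dihydro-2H-chromen-7-ol
Conditions: HCl, MeOH, rt → 40 °C
Reagents that add atoms: none
Why: Acid-catalysed acetal exchange with methanol should remove all three MOM groups; the monosubstituted alkenes would have to protonate to secondary cations and should survive dilute acid, and C3 carries no acidifying group.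

**Compound list**

1 | 5-bromo-2-fluorophenol | Oc1cc(Br)ccc1F | starting material
2 | 4-bromo-1-fluoro-2-(methoxymethoxy)benzene | COCOc1cc(Br)ccc1F | intermediate
3 | 2-[4-bromo-2-(methoxymethoxy)phenyl]-2-methylpropanenitrile | COCOc1cc(Br)ccc1C(C)(C)C#N | intermediate
4 | 2-[4-bromo-2-(methoxymethoxy)phenyl]-2-methylpropanal | COCOc1cc(Br)ccc1C(C)(C)C=O | intermediate
5 | 4-bromo-2-(methoxymethoxy)-1-(2-methylbut-3-en-2-yl)benzene | COCOc1cc(Br)ccc1C(C)(C)C=C | intermediate
6 | 4-iodo-2-(methoxymethoxy)-1-(2-methylbut-3-en-2-yl)benzene | COCOc1cc(I)ccc1C(C)(C)C=C | intermediate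
7 | [3-(methoxymethoxy)-4-(2-methylbut-3-en-2-yl)phenyl]lithium (not isolated) | COCOc1cc([Li])ccc1C(C)(C)C=C | intermediate
8 | dimethyl [3-(methoxymethoxy)-4-(2-methylbut-3-en-2-yl)phenyl]boronate (not isolated) | COCOc1cc(B(OC)OC)ccc1C(C)(C)C=C | intermediate
9 | 3-(methoxymethoxy)-4-(2-methylbut-3-en-2-yl)phenol | COCOc1cc(O)ccc1C(C)(C)C=C | intermediate
10 | 2,4-bis(methoxymethoxy)-1-(2-methylbut-3-en-2-yl)benzene | COCOc1ccc(C(C)(C)C=C)c(OCOC)c1 | intermediate
11 | 1-bromo-2,4-bis(methoxymethoxy)-5-(2-methylbut-3-en-2-yl)benzene | C=CC(C)(C)c1cc(Br)c(OCOC)cc1OCOC | intermediate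
12 | 3-iodooxetane | IC1COC1 | starting material
13 | oxetan-3-ylzinc iodide (not isolated) | I[Zn]C1COC1 | intermediate
14 | 3-[2,4-bis(methoxymethoxy)-5-(2-methylbut-3-en-2-yl)phenyl]oxetane | C=CC(C)(C)c1cc(C2COC2)c(OCOC)cc1OCOC | intermediate
15 | {(2R)-2-[2,4-bis(methoxymethoxy)-5-(2-methylbut-3-en-2-yl)phenyl]-3-bromopropoxy}trimethylsilane (not isolated) | C[Si](C)(C)OC[C@@H](c1cc(C(C)(C)C=C)c(OCOC)cc1OCOC)CBr | intermediate
16 | (2R)-2-[2,4-bis(methoxymethoxy)-5-(2-methylbut-3-en-2-yl)phenyl]-3-bromopropan-1-ol | OC[C@@H](c1cc(C(C)(C)C=C)c(OCOC)cc1OCOC)CBr | intermediate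
17 | (3R)-3-[2,4-bis(methoxymethoxy)-5-(2-methylbut-3-en-2-yl)phenyl]-7-(methoxymethoxy)-6-(2-methylbut-3-en-2-yl)-3,4-dihydro-2H-chromene | C=CC(C)(C)c1cc2c(cc1OCOC)OC[C@@H](c1cc(C(C)(C)C=C)c(OCOC)cc1OCOC)C2 | intermediate
18 | manuifolin E, (3R)-3-[2,4-dihydroxy-5-(2-methylbut-3-en-2-yl)phenyl]-6-(2-methylbut-3-en-2-yl)-3,4-dihydro-2H-chromen-7-ol | C=CC(C)(C)c1cc2c(cc1O)OC[C@@H](c1cc(C(C)(C)C=C)c(O)cc1O)C2 | target

**Step count and risks**

Total step count: 12. Longest linear sequence: 11 steps (steps 1, 2, 3, 4, 6, 7, 8, 9, 10, 11, 12); step 5 is the one-step branch to the ring-A partner.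

Steps most likely to fail:

Step 11 (proposed new method). Several processes may compete:
- base-induced dehydrobromination of the bromohydrin, or its closure back to the oxetane, before it reaches palladium;
- slow SN2-type oxidative addition of the β-branched bromide;
- a second C–H palladation at C8, or failure of norbornene extrusion, leading to norbornane-containing products;
- β-hydride elimination of the alkoxopalladium species in place of C–O reductive elimination.

The fallback makes the same two bonds in two separate operations of known type and sets out from 16 and 5, returning at 17. Compound 16 is silylated (TBSCl, imidazole, DMF) to tert-butyl{(2R)-2-[2,4-bis(methoxymethoxy)-5-(2-methylbut-3-en-2-yl)phenyl]-3-bromopropoxy}dimethylsilane F1. Compound 5 is iodinated para to its acetal oxygen (N-iodosuccinimide, cat. TFA, MeCN, 0 °C → rt) to 1-bromo-2-iodo-5-(methoxymethoxy)-4-(2-methylbut-3-en-2-yl)benzene F2. Zinc insertion into F1 (Zn dust, LiCl, THF, 50 °C) gives the (R)-configured alkylzinc bromide F3. Negishi coupling of F3 at the C–I bond of F2 (PdCl2(dppf), THF, rt → 40 °C) forms C4–C4a and gives tert-butyl{(2R)-2-[2,4-bis(methoxymethoxy)-5-(2-methylbut-3-en-2-yl)phenyl]-3-[2-bromo-4-(methoxymethoxy)-5-(2-methylbut-3-en-2-yl)phenyl]propoxy}dimethylsilane F4. Desilylation (TBAF, THF) gives (2R)-2-[2,4-bis(methoxymethoxy)-5-(2-methylbut-3-en-2-yl)phenyl]-3-[2-bromo-4-(methoxymethoxy)-5-(2-methylbut-3-en-2-yl)phenyl]propan-1-ol F5. Intramolecular palladium-catalysed aryl etherification (Pd(OAc)2, 2-(di-tert-butylphosphino)-1,1'-binaphthyl, Cs2CO3, toluene, 80 °C) forms O1–C8a and gives 17.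

Step 10. TMSBr may cleave the MOM acetals, the ortho acetal oxygen may take part in opening the activated oxetane, and the catalyst may discriminate the enantiotopic CH2 groups poorly for an ortho-substituted aryl. The fallback sets out from 11, bypasses 14 and returns at 16. Palladium-catalysed arylation of diethyl malonate with 11 (Pd2(dba)3, P(t-Bu)3, K3PO4, toluene, 70 °C) gives diethyl 2-[2,4-bis(methoxymethoxy)-5-(2-methylbut-3-en-2-yl)phenyl]propanedioate F6. Reduction (LiAlH4, THF, 0 °C → rt) gives the prochiral 2-[2,4-bis(methoxymethoxy)-5-(2-methylbut-3-en-2-yl)phenyl]propane-1,3-diol F7. Lipase-catalysed desymmetrising monoacetylation (Pseudomonas cepacia lipase, vinyl acetate, t-BuOMe, rt; the opposite series is reachable by lipase hydrolysis of the diacetate) should give (2S)-2-[2,4-bis(methoxymethoxy)-5-(2-methylbut-3-en-2-yl)phenyl]-3-hydroxypropyl acetate F8. Appel bromination (CBr4, PPh3, CH2Cl2, 0 °C) gives (2R)-2-[2,4-bis(methoxymethoxy)-5-(2-methylbut-3-en-2-yl)phenyl]-3-bromopropyl acetate F9, and methanolysis (K2CO3, MeOH, 0 °C) gives 16.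

Step 9. Oxidative addition at the hindered, electron-rich C–Br bond may be slow, and the oxetanylzinc reagent may be lost by protonation or ring opening. The fallback reverses the polarity of the coupling, sets out from 11 and 12 and returns at 14. Bromine–lithium exchange on 11 (n-BuLi, THF, −78 °C) gives [2,4-bis(methoxymethoxy)-5-(2-methylbut-3-en-2-yl)phenyl]lithium F10. Borylation (B(Oi-Pr)3, then aq. NH4Cl) gives [2,4-bis(methoxymethoxy)-5-(2-methylbut-3-en-2-yl)phenyl]boronic acid F11. Nickel-catalysed alkyl–aryl Suzuki–Miyaura coupling of F11 with 3-iodooxetane 12 (NiI2, trans-2-aminocyclohexanol hydrochloride, NaHMDS, i-PrOH, 80 °C) gives 14.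

Further compounds
F1 | step 11 | tert-butyl{(2R)-2-[2,4-bis(methoxymethoxy)-5-(2-methylbut-3-en-2-yl)phenyl]-3-bromopropoxy}dimethylsilane | CC(C)(C)[Si](C)(C)OC[C@@H](c1cc(C(C)(C)C=C)c(OCOC)cc1OCOC)CBr
F2 | step 11 | 1-bromo-2-iodo-5-(methoxymethoxy)-4-(2-methylbut-3-en-2-yl)benzene | C=CC(C)(C)c1cc(I)c(Br)cc1OCOC
F3 | step 11 | {(2R)-2-[2,4-bis(methoxymethoxy)-5-(2-methylbut-3-en-2-yl)phenyl]-3-[(tert-butyldimethylsilyl)oxy]propyl}zinc bromide | CC(C)(C)[Si](C)(C)OC[C@@H](c1cc(C(C)(C)C=C)c(OCOC)cc1OCOC)C[Zn]Br
F4 | step 11 | tert-butyl{(2R)-2-[2,4-bis(methoxymethoxy)-5-(2-methylbut-3-en-2-yl)phenyl]-3-[2-bromo-4-(methoxymethoxy)-5-(2-methylbut-3-en-2-yl)phenyl]propoxy}dimethylsilane | CC(C)(C)[Si](C)(C)OC[C@@H](c1cc(C(C)(C)C=C)c(OCOC)cc1OCOC)Cc1cc(C(C)(C)C=C)c(OCOC)cc1Br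
F5 | step 11 | (2R)-2-[2,4-bis(methoxymethoxy)-5-(2-methylbut-3-en-2-yl)phenyl]-3-[2-bromo-4-(methoxymethoxy)-5-(2-methylbut-3-en-2-yl)phenyl]propan-1-ol | OC[C@@H](c1cc(C(C)(C)C=C)c(OCOC)cc1OCOC)Cc1cc(C(C)(C)C=C)c(OCOC)cc1Br
F6 | step 10 | diethyl 2-[2,4-bis(methoxymethoxy)-5-(2-methylbut-3-en-2-yl)phenyl]propanedioate | CCOC(=O)C(C(=O)OCC)c1cc(C(C)(C)C=C)c(OCOC)cc1OCOC
F7 | step 10 | 2-[2,4-bis(methoxymethoxy)-5-(2-methylbut-3-en-2-yl)phenyl]propane-1,3-diol | OCC(CO)c1cc(C(C)(C)C=C)c(OCOC)cc1OCOC
F8 | step 10 | (2S)-2-[2,4-bis(methoxymethoxy)-5-(2-methylbut-3-en-2-yl)phenyl]-3-hydroxypropyl acetate | CC(=O)OC[C@@H](c1cc(C(C)(C)C=C)c(OCOC)cc1OCOC)CO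
F9 | step 10 | (2R)-2-[2,4-bis(methoxymethoxy)-5-(2-methylbut-3-en-2-yl)phenyl]-3-bromopropyl acetate | CC(=O)OC[C@@H](c1cc(C(C)(C)C=C)c(OCOC)cc1OCOC)CBr
F10 | step 9 | [2,4-bis(methoxymethoxy)-5-(2-methylbut-3-en-2-yl)phenyl]lithium | [Li]c1cc(C(C)(C)C=C)c(OCOC)cc1OCOC
F11 | step 9 | [2,4-bis(methoxymethoxy)-5-(2-methylbut-3-en-2-yl)phenyl]boronic acid | OB(O)c1cc(C(C)(C)C=C)c(OCOC)cc1OCOC
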